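Links are the product wanted and rings are the loss, so the thing to watch is the ratio in which the two are being made at each moment.

| flask | first end groups | second end groups | protic impurity | remark | time |
|---|---|---|---|---|---|
| north-west | 10 mM | 10.2 mM | 3 mM | run made earlier |  |
| north | 10 mM | 10.2 mM | 4.2 mM | run made earlier |  |
| south-west | 10 mM | 10.2 mM | 6.6 mM | run made earlier |  |
| alder | 10 mM (in portions, 5, over 10 min) | 10.2 mM | 3.00 mM | first portion at the start, last at 10 min | 12 min |
| maple | 10 mM | 10.2 mM | 3.00 mM | everything together at the start | 12 min |
| elm | 10 mM (fed, over 10 min) | 10.2 mM | 3.00 mM | all else is in the flask from the start; the feed brings no volume worth counting | 12 min |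
| larch | 10 mM | 10.2 mM (fed, over 10 min) | 3.00 mM | all else is in the flask from the start; the feed brings no volume worth counting | 12 min |

north-west run (percent of the first end groups charged)

| time / min | links / % | rings / % | first end groups / % |
|---|---|---|---|
| 1.50 | 8.9 | 7.9 | 83.3 |
| 4.00 | 12.0 | 18.6 | 68.0 |
| 8.00 | 10.9 | 26.3 | 60.7 |
| 12.0 | 8.5 | 25.4 | 60.4 |

north run (percent of the first end groups charged)

| time / min | links / % | rings / % | first end groups / % |
|---|---|---|---|
| 2.00 | 10.0 | 10.0 | 79.2 |
| 5.00 | 11.8 | 22.0 | 64.2 |
| 10.0 | 9.6 | 25.0 | 60.6 |
| 15.0 | 7.9 | 25.6 | 61.1 |

south-west run (percent of the first end groups charged)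

| time / min | links / % | rings / % | first end groups / % |
|---|---|---|---|
| 2.00 | 9.3 | 10.2 | 79.3 |
| 5.00 | 10.8 | 22.3 | 64.5 |
| 10.0 | 9.3 | 24.0 | 62.5 |
| 15.0 | 8.2 | 24.7 | 62.6 |



Each earlier reading carries a scatter of 0.3 percentage points (standard deviation).

- the flask that comes out highest in share of links in links plus rings, or "all alike" when all lie within 1.5 percentage points (alder / maple / elm / larch / all alike)
- share of links in links plus rings at the end, alder
- share of links in links plus rings at the end, maple
- share of links in links plus rings at the end, elm
- share of links in links plus rings at the end, larch

**How fast do rings form?** In the north-west run, per minute and per first end group present, rings form at 0.0575 min⁻¹ up to the first reading and at 0.0566 min⁻¹ over the next stretch, so this reads as steady.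

**And links?** Links gained against rings stand at 1.13 over the first stretch, then 0.290. I therefore take link making to follow c(second end groups), while ring making needs them merely present.

**What do you carry forward?** Drawn back in a straight line, the ratio (a selectivity factor) starts at 1.44, where c(second end groups) is 10.2 mM. That gives the crossover concentration, the c(second end groups) at which links and rings form equally fast: 7.08 mM. First end groups cancel from this ratio.

**So feeding first end groups changes nothing?** It does. In the north-west run, first end groups took about 3.96 mM of the 10.2 mM charged as second end groups, so 6.24 mM went elsewhere, more than the 3 mM of impurity. Late first end groups therefore meet a lower c(second end groups). I put alder and elm below maple, with elm lowest of the two.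

**And maple?** It is the north-west recipe, which reads 25.1 %.

**Larch?** The links of the north-west run at 4.00 min, set against the crossover, put a rate of 0.283 min⁻¹ on that loss. In larch, the feed brings 1.02 mM min⁻¹ and rings demand 0.566 mM min⁻¹, so I reckon c(second end groups) holds near 1.61 mM. That gives a link share of about 18.5 %, and maple stays highest in my reckoning.

The forecast differs: it gives 42 %, 25.3 %, 45 % and 35 % for alder, maple, elm and larch, and picks elm, “so link share is highest for elm”.

The flasks give 19.4 %, 26.5 %, 16.4 % and 10.8 % in that order, so maple comes highest.

    first end groups + second end groups → links (k = 0.150 M⁻¹ s⁻¹)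
    first end groups + second end groups → rings, rate k2*[first end groups] as long as [second end groups] is above zero (k = 9.60 × 10⁻⁴ s⁻¹)
    second end groups + protic impurity → quenched reagent (k = 0.240 M⁻¹ s⁻¹)
    links ⇌ isomer of the product (K = 1.30, k = 7.90 × 10⁻⁴ s⁻¹)
    second end groups → decomposed reagent (k = 0.00510 s⁻¹)

In larch, c(second end groups) averaged 1.06 mM over the first 10 min, below the 1.61 mM I reckoned. Divided by the crossover I read from the north-west run, 7.08 mM, that mean gives links against rings of 0.150, which is a link share of 13.0 %. Larch itself ends at 10.8 %.

All runs were computed with constants of no real substance.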